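Which flask ends highest in excess of left-handed product, the one held cold, the one held hot, or the one moved from hot to cold for its last minute?

| setting | east | west | south-east |
|---|---|---|---|
| left-handed substrate | 0.10 M | 0.10 M | 0.10 M |
| partner | 0.200 M | 0.200 M | 0.200 M |
| racemization catalyst | 0.20 mM | 0.20 mM | 0.20 mM |
| added ligand | 0.16 mM | 0.16 mM | 0.16 mM |
| right-handed substrate | 0.10 M | 0.10 M | 0.10 M |
| temperature | 30 °C | 50 °C |  |
| time | 4.0 min | 4.0 min | 4.0 min |
| remark |  |  | at 50 °C until 3.0 min, from then on at 30 °C |

    partner + left-handed substrate → left-handed product (k1 = 0.0066 /M/s, Ea1 = 70.0 kJ/mol)
    partner + right-handed substrate → right-handed product (k2 = 4.1 × 10⁻⁴ /M/s, Ea2 = 69.0 kJ/mol)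
    left-handed substrate + racemization catalyst ⇌ right-handed substrate + racemization catalyst, rate k3*[racemization catalyst]*[left-handed substrate] forward; the back reaction follows from the equilibrium constant (k3 = 1.1 /M/s, Ea3 = 58.0 kJ/mol)
    racemization catalyst + added ligand ⇌ idle complex (K4 = 3700 /M, k4 = 66 /M/s, Ea4 = 36.0 kJ/mol, ΔH4 = −56.0 kJ/mol)
    (constants at 50 °C)

- partner is single-handed; left-handed substrate and right-handed substrate are mirror images of each other, charged as a racemate, each of them at the stated concentration
- the list of constants is for 50 °C, to be carried to other temperatures by the activation energies and enthalpies
- an excess is the difference of the two amounts in percent of their sum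
- an excess is below zero if the other one leads
- the handed part of partner does not stay in what it makes, so the products of the two hands are mirror images too

- the flask that comes out highest in excess of left-handed product over right-handed product, or "all alike" when all lie within 1.5 percentage points (east / west / south-east / all alike)
- excess of left-handed product over right-handed product at the end, east
- excess of left-handed product over right-handed product at the end, west
- excess of left-handed product over right-handed product at the end, south-east

The left-handed step alone would give an excess of 100%, so the reckoning starts there, in west at 50 °C. The concentration to watch is [partner]: held at its charge, it makes the loss of each hand pseudo-first-order. The exponent of that loss is the dose, the rate constant of the left-handed step times [partner] times time, 0.317 in west. That dose turns 27.2% of the left-handed charge into product, which uses 13.6% of the partner charge, so holding [partner] is a fair start.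

Adding the right-handed step brings in the selectivity factor, the ratio of the two rate constants, 16.1. The right-handed dose is the dose divided by this factor, and it converts 1.95% of its charge. At vanishing dose the excess would be 88.3%, and it slips as left-handed substrate thins, to 86.6% for west.

Racemization comes next. Both forms have the same energy, so its net flow follows the gap between the hands, which start equal. Even with the end gap counted for the whole time and the catalyst counted as free, it returns 1.33% of the left-handed charge in west, less than the share consumed, so the reckoning leaves it out. The added ligand binds catalyst, which shrinks this term further, and it is left out too.

East at 30 °C scales the left-handed rate constant by 0.179, giving a dose of 0.0568 and a selectivity factor of 15.7, hence 87.7%. South-east spends 3.0 min hot and the rest cold, which sums to a dose of 0.252 and, with the selectivity factor of the hot part kept throughout, gives 87.0%. East and west differ by less than the margin of 1.5 percentage points, so this reckoning says all alike.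

The forecast gives 87.8% for east, 86.8% for west and 87% for south-east, hence all alike, holding that “each flask behaves as a near-plain kinetic resolution”.

The flasks end at 87.7% in east, 86.8% in west and 87.1% in south-east: all alike.

The gauge to watch is the left-handed substrate remaining. The dose leaves 72.8% of it in west, and the flask shows 75%. A neighbour of west with 0.80 M of partner, 8.00 equiv to left-handed substrate, has a dose of 1.27. The same reckoning gives it an excess of 80.9% and leaves 28.1% of the left-handed charge. That neighbour ends at 81.6%, lower than west, with 31% of its left-handed substrate and 90% of its partner still there.

The numbers of this flask were set for the occasion; the run is a simulation.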